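**Retrosynthetic overview**
1. The target is cut at the ester to the allylic alcohol 19; the Z-cinnamate is built on the substrate by a Z-selective Horner–Wadsworth–Emmons olefination.
2. C4–C15: 19 comes from the C3=C4 enol triflate of a trans-fused 4-decalone and a hydroxymethyl anion equivalent (Bu3SnCH2OH); the acrylate comes from α-methylenation of a CH2CO2Me side chain.
3. Key bond C6–C7: ring B is closed from the 2-methylene ketone/enoate 9 with SmI2. The enone β-carbon reacts as a ketone homoenolate and attacks the enoate β-carbon, two carbons that are both acceptors in the substrate; this sets C7, and C5 is then set trans by protonation and equilibration.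
4. 9 comes from 3-methylcyclohex-2-enone by catalytic asymmetric conjugate addition (sets C10), cross metathesis and Mannich methylenation.
5. Ring order: ring A is bought (the cyclohexenone); ring B is formed in the key step.

Assumption: 2-(diphenoxyphosphoryl)acetic acid and (tributylstannyl)methanol are taken as catalogue reagents; atom labels C1–C15 follow eudesmane numbering (C10 carries the angular methyl, C5 is the other ring-fusion carbon, C4 carries C15, C7 carries the C11–C13 side chain).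

**Route**

Step 1
Reactants: 1 3-methylcyclohex-2-en-1-one; 2 but-3-en-1-ylmagnesium bromide
Product: 4 triethyl{[(3R)-3-(but-3-en-1-yl)-3-methylcyclohex-1-en-1-yl]oxy}silane, via bromomagnesium enolate 3 (not isolated)
Conditions: Cu(OTf)2 (3 mol %), chiral C2-symmetric imidazolinium chloride (carbene precursor, 4 mol %), Et2O, 0 °C; then Et3SiCl, Et3N, HMPA, 0 °C to rt
Reagents that add atoms: chlorotriethylsilane, CC[Si](Cl)(CC)CC
Why: Copper–carbene-catalysed asymmetric conjugate addition of the Grignard reagent to the β-methyl enone creates the quaternary C10 stereocentre under ligand control (the ligand antipode that gives the R adduct is used), and O-silylation of the regiodefined enolate stores the C4=C5 enol position for the later C5 functionalisation.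

Step 2
Reactants: 4 triethyl{[(3R)-3-(but-3-en-1-yl)-3-methylcyclohex-1-en-1-yl]oxy}silane; 5 methyl acrylate
Product: 6 methyl (2E)-5-[(1R)-1-methyl-3-(triethylsilyloxy)cyclohex-2-en-1-yl]pent-2-enoate
Conditions: RuCl2(H2IMes)(=CH-C6H4-2-OiPr) (second-generation Hoveyda–Grubbs catalyst, 3 mol %), methyl acrylate (5 equiv), CH2Cl2, 40 °C
Reagents that add atoms: none
Why: Olefin cross metathesis of a terminal alkene and an acrylate is E-selective and leaves the hindered trisubstituted silyl enol ether and the C10 stereocentre untouched.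

Step 3
Reactants: 6 methyl (2E)-5-[(1R)-1-methyl-3-(triethylsilyloxy)cyclohex-2-en-1-yl]pent-2-enoate
Product: 9 methyl (2E)-5-[(1R)-1-methyl-2-methylidene-3-oxocyclohexyl]pent-2-enoate, via Mannich base 7 (not isolated), via trimethylammonium iodide 8 (not isolated)
Conditions: Me2N=CH2+ I− (1.3 equiv), CH2Cl2, rt; then MeI, rt; then aq. NaHCO3, rt
Reagents that add atoms: N,N-dimethylmethyleneiminium iodide (Eschenmoser's salt), C=[N+](C)C.[I-]
Why: Mannich reaction of the silyl enol ether puts the aminomethyl group regiospecifically on C5, and quaternisation followed by E1cB elimination (Eschenmoser methylenation) gives the exocyclic enone, erasing the transient C5 stereocentre.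

Step 4
Reactants: 9 methyl (2E)-5-[(1R)-1-methyl-2-methylidene-3-oxocyclohexyl]pent-2-enoate
Product: 11 methyl 2-[(2R,4aR,8aR)-4a-methyl-8-oxodecahydronaphthalen-2-yl]acetate, via cis-fused C5 epimer 10 (not isolated)
Conditions: SmI2 (2.5 equiv), HMPA, t-BuOH (2 equiv), THF (0.01 M), −78 °C to 0 °C; then NaOMe (0.2 equiv), MeOH, rt
Reagents that add atoms: none
Why: Samarium diiodide reduces the enone to a radical anion whose β-carbon C6 acts as a ketone homoenolate and adds 6-exo-trig to the enoate β-carbon C7 (reductive β,β-coupling of two Michael acceptors, hydrodimerisation type) through a chair transition state in which ring A forces the angular methyl axial and the enoate sits equatorial, so the C7 side chain ends cis to the methyl group, and protonation of the resulting enolate followed by NaOMe equilibration gives the more stable trans-fused 5α-H ketone.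

Step 5
Reactants: 11 methyl 2-[(2R,4aR,8aR)-4a-methyl-8-oxodecahydronaphthalen-2-yl]acetate
Product: 13 methyl 2-[(2R,4aS,8aR)-4a-methyl-8-{[(trifluoromethyl)sulfonyl]oxy}-1,2,3,4,4a,5,6,8a-octahydronaphthalen-2-yl]acetate, via potassium enolate 12 (not isolated)
Conditions: KN(SiMe3)2 (1.05 equiv), THF, −78 °C (ketone added to base); then PhNTf2, −78 °C to 0 °C
Reagents that add atoms: N-phenylbis(trifluoromethanesulfonimide), O=S(=O)(N(c1ccccc1)S(=O)(=O)C(F)(F)F)C(F)(F)F
Why: Kinetic deprotonation takes the unhindered C3 methylene rather than the ring-fusion C5–H or the less acidic ester α-CH2, and O-triflation (regioselective enol triflate formation) fixes the C3=C4 double bond without touching C5.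

Step 6
Reactants: 13 methyl 2-[(2R,4aS,8aR)-4a-methyl-8-{[(trifluoromethyl)sulfonyl]oxy}-1,2,3,4,4a,5,6,8a-octahydronaphthalen-2-yl]acetate
Product: 17 methyl 2-[(2R,4aS,8aR)-4a-methyl-8-{[(trifluoromethyl)sulfonyl]oxy}-1,2,3,4,4a,5,6,8a-octahydronaphthalen-2-yl]prop-2-enoate, via lithium ester enolate 14 (not isolated), via Mannich base 15 (not isolated), via trimethylammonium iodide 16 (not isolated)
Conditions: LiN(iPr)2 (1.2 equiv), THF, −78 °C; Me2N=CH2+ I−, −78 °C to rt; then MeI, MeOH, rt; then aq. NaHCO3, rt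
Reagents that add atoms: N,N-dimethylmethyleneiminium iodide (Eschenmoser's salt), C=[N+](C)C.[I-]
Why: Eschenmoser methylenation of the ester enolate (Mannich reaction, quaternisation, E1cB loss of trimethylamine) can only eliminate towards C11=C13, so the α-substituted acrylate forms without touching C7 or the enol triflate.

Step 7
Reactants: 17 methyl 2-[(2R,4aS,8aR)-4a-methyl-8-{[(trifluoromethyl)sulfonyl]oxy}-1,2,3,4,4a,5,6,8a-octahydronaphthalen-2-yl]prop-2-enoate; 18 (tributylstannyl)methanol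
Product: 19 methyl 2-[(2R,4aR,8aR)-8-(hydroxymethyl)-4a-methyl-1,2,3,4,4a,5,6,8a-octahydronaphthalen-2-yl]prop-2-enoate
Conditions: Pd(PPh3)4 (5 mol %), LiCl (3 equiv), 1,4-dioxane, 95 °C
Reagents that add atoms: none
Why: Stille (Kosugi–Migita) coupling transfers the hydroxymethyl group, a carbinol carbon used as a nucleophile, to the former carbonyl carbon C4 of the enol triflate, keeping the C3=C4 position and all stereocentres.

Step 8
Reactants: 19 methyl 2-[(2R,4aR,8aR)-8-(hydroxymethyl)-4a-methyl-1,2,3,4,4a,5,6,8a-octahydronaphthalen-2-yl]prop-2-enoate; 20 2-(diphenoxyphosphoryl)acetic acid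
Product: 21 methyl 2-[(2R,4aR,8aR)-8-({[2-(diphenoxyphosphoryl)acetyl]oxy}methyl)-4a-methyl-1,2,3,4,4a,5,6,8a-octahydronaphthalen-2-yl]prop-2-enoate
Conditions: DCC (1.2 equiv), DMAP (10 mol %), CH2Cl2, 0 °C to rt
Reagents that add atoms: none
Why: Steglich esterification acylates the unhindered primary allylic alcohol under neutral conditions that do not disturb the acrylate or the ring alkene.

Step 9
Reactants: 21 methyl 2-[(2R,4aR,8aR)-8-({[2-(diphenoxyphosphoryl)acetyl]oxy}methyl)-4a-methyl-1,2,3,4,4a,5,6,8a-octahydronaphthalen-2-yl]prop-2-enoate; 22 4-[(tert-butyldimethylsilyl)oxy]benzaldehyde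
Product: 25 methyl 2-[(2R,4aR,8aR)-8-({[(2Z)-3-(4-hydroxyphenyl)prop-2-enoyl]oxy}methyl)-4a-methyl-1,2,3,4,4a,5,6,8a-octahydronaphthalen-2-yl]prop-2-enoate, via sodium phosphonate carbanion 23 (not isolated), via aryl silyl ether 24 (not isolated)
Conditions: NaH (1.05 equiv), THF, −78 °C; then 22, −78 °C to 0 °C; then AcOH (2 equiv), Bu4NF (1.1 equiv), 0 °C
Reagents that add atoms: none
Why: The diaryl phosphonate gives the Z-cinnamate by Ando-type Horner–Wadsworth–Emmons olefination (fast, irreversible collapse of the syn oxaphosphetane; about 9:1 Z:E expected, minor E isomer removed by chromatography), and acetic-acid-buffered fluoride cleaves the aryl silyl ether without ester cleavage or Z/E isomerisation.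

**Compound list**
1 | 3-methylcyclohex-2-en-1-one | CC1=CC(=O)CCC1 | starting material
2 | but-3-en-1-ylmagnesium bromide | C=CCC[Mg]Br | starting material
3 | bromomagnesium (3R)-3-(but-3-en-1-yl)-3-methylcyclohex-1-en-1-olate | C=CCC[C@@]1(C)CCCC(O[Mg]Br)=C1 | intermediate
4 | triethyl{[(3R)-3-(but-3-en-1-yl)-3-methylcyclohex-1-en-1-yl]oxy}silane | C=CCC[C@@]1(C)CCCC(O[Si](CC)(CC)CC)=C1 | intermediate
5 | methyl acrylate (methyl prop-2-enoate) | C=CC(=O)OC | starting material
6 | methyl (2E)-5-[(1R)-1-methyl-3-(triethylsilyloxy)cyclohex-2-en-1-yl]pent-2-enoate | COC(=O)/C=C/CC[C@@]1(C)CCCC(O[Si](CC)(CC)CC)=C1 | intermediate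
7 | methyl (2E)-5-[(1R)-2-[(dimethylamino)methyl]-1-methyl-3-oxocyclohexyl]pent-2-enoate (both C2 epimers) | COC(=O)/C=C/CC[C@@]1(C)CCCC(=O)C1CN(C)C | intermediate
8 | {[(2R)-2-[(3E)-5-methoxy-5-oxopent-3-en-1-yl]-2-methyl-6-oxocyclohexyl]methyl}trimethylammonium iodide | COC(=O)/C=C/CC[C@@]1(C)CCCC(=O)C1C[N+](C)(C)C.[I-] | intermediate
9 | methyl (2E)-5-[(1R)-1-methyl-2-methylidene-3-oxocyclohexyl]pent-2-enoate | COC(=O)/C=C/CC[C@@]1(C)CCCC(=O)C1=C | intermediate
10 | methyl 2-[(2R,4aR,8aS)-4a-methyl-8-oxodecahydronaphthalen-2-yl]acetate (cis-fused, 5β-H) | COC(=O)C[C@@H]1CC[C@@]2(C)CCCC(=O)[C@H]2C1 | intermediate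
11 | methyl 2-[(2R,4aR,8aR)-4a-methyl-8-oxodecahydronaphthalen-2-yl]acetate (trans-fused, 5α-H, 7β side chain, 10β-methyl) | COC(=O)C[C@@H]1CC[C@@]2(C)CCCC(=O)[C@@H]2C1 | intermediate
12 | potassium (4aS,7R,8aR)-7-(2-methoxy-2-oxoethyl)-4a-methyl-3,4,4a,5,6,7,8,8a-octahydronaphthalen-1-olate | COC(=O)C[C@@H]1CC[C@@]2(C)CCC=C([O-])[C@@H]2C1.[K+] | intermediate
13 | methyl 2-[(2R,4aS,8aR)-4a-methyl-8-{[(trifluoromethyl)sulfonyl]oxy}-1,2,3,4,4a,5,6,8a-octahydronaphthalen-2-yl]acetate | COC(=O)C[C@@H]1CC[C@@]2(C)CCC=C(OS(=O)(=O)C(F)(F)F)[C@@H]2C1 | intermediate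
14 | lithium ester enolate of 13 (lithium 1-methoxy-2-[(2R,4aS,8aR)-4a-methyl-8-(triflyloxy)-1,2,3,4,4a,5,6,8a-octahydronaphthalen-2-yl]ethen-1-olate) | [Li+].COC([O-])=C[C@@H]1CC[C@@]2(C)CCC=C(OS(=O)(=O)C(F)(F)F)[C@@H]2C1 | intermediate
15 | methyl 3-(dimethylamino)-2-[(2R,4aS,8aR)-4a-methyl-8-{[(trifluoromethyl)sulfonyl]oxy}-1,2,3,4,4a,5,6,8a-octahydronaphthalen-2-yl]propanoate (both C2 epimers) | COC(=O)C(CN(C)C)[C@@H]1CC[C@@]2(C)CCC=C(OS(=O)(=O)C(F)(F)F)[C@@H]2C1 | intermediate
16 | trimethylammonium iodide of 15 (N-methylated 15) | COC(=O)C(C[N+](C)(C)C)[C@@H]1CC[C@@]2(C)CCC=C(OS(=O)(=O)C(F)(F)F)[C@@H]2C1.[I-] | intermediate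
17 | methyl 2-[(2R,4aS,8aR)-4a-methyl-8-{[(trifluoromethyl)sulfonyl]oxy}-1,2,3,4,4a,5,6,8a-octahydronaphthalen-2-yl]prop-2-enoate | C=C(C(=O)OC)[C@@H]1CC[C@@]2(C)CCC=C(OS(=O)(=O)C(F)(F)F)[C@@H]2C1 | intermediate
18 | (tributylstannyl)methanol | OC[Sn](CCCC)(CCCC)CCCC | starting material
19 | methyl 2-[(2R,4aR,8aR)-8-(hydroxymethyl)-4a-methyl-1,2,3,4,4a,5,6,8a-octahydronaphthalen-2-yl]prop-2-enoate | C=C(C(=O)OC)[C@@H]1CC[C@@]2(C)CCC=C(CO)[C@@H]2C1 | intermediate
20 | 2-(diphenoxyphosphoryl)acetic acid | OC(=O)CP(=O)(Oc1ccccc1)Oc1ccccc1 | starting material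
21 | methyl 2-[(2R,4aR,8aR)-8-({[2-(diphenoxyphosphoryl)acetyl]oxy}methyl)-4a-methyl-1,2,3,4,4a,5,6,8a-octahydronaphthalen-2-yl]prop-2-enoate | C=C(C(=O)OC)[C@@H]1CC[C@@]2(C)CCC=C(COC(=O)CP(=O)(Oc3ccccc3)Oc3ccccc3)[C@@H]2C1 | intermediate
22 | 4-[(tert-butyldimethylsilyl)oxy]benzaldehyde | O=Cc1ccc(O[Si](C)(C)C(C)(C)C)cc1 | starting material
23 | sodium salt of the phosphonate carbanion of 21 | C=C(C(=O)OC)[C@@H]1CC[C@@]2(C)CCC=C(COC(=O)[CH-]P(=O)(Oc3ccccc3)Oc3ccccc3)[C@@H]2C1.[Na+] | intermediate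
24 | methyl 2-[(2R,4aR,8aR)-8-({[(2Z)-3-{4-[(tert-butyldimethylsilyl)oxy]phenyl}prop-2-enoyl]oxy}methyl)-4a-methyl-1,2,3,4,4a,5,6,8a-octahydronaphthalen-2-yl]prop-2-enoate | C=C(C(=O)OC)[C@@H]1CC[C@@]2(C)CCC=C(COC(=O)/C=C\c3ccc(O[Si](C)(C)C(C)(C)C)cc3)[C@@H]2C1 | intermediate
25 | methyl 2-[(2R,4aR,8aR)-8-({[(2Z)-3-(4-hydroxyphenyl)prop-2-enoyl]oxy}methyl)-4a-methyl-1,2,3,4,4a,5,6,8a-octahydronaphthalen-2-yl]prop-2-enoate (CNP0161949.2) | C=C(C(=O)OC)[C@@H]1CC[C@@]2(C)CCC=C(COC(=O)/C=C\c3ccc(O)cc3)[C@@H]2C1 | target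

**Step count and risks**

Total step count: 9. Longest linear sequence: 9 steps (1 to 25).

The step most at risk is step 4. The radical anion may simply be reduced to the 2-methyl ketone, may dimerise, or may close ring B with poor selectivity at C7. The fallback sets out from 9 and drops the electron-transfer chemistry. Aqueous HI (CH2Cl2, 0 °C) adds across the exocyclic enone to give methyl (2E)-5-[(1R)-2-(iodomethyl)-1-methyl-3-oxocyclohexyl]pent-2-enoate F4. Bu3SnH with AIBN (benzene, 80 °C, slow addition) then generates the primary C6 radical, which closes ring B by 6-exo-trig conjugate addition to the enoate. The same NaOMe equilibration brings the route back at 11.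

Second is step 1, where the ee of the quaternary centre and the silylation of the magnesium enolate may be unsatisfactory. The fallback sets out from 2 and exchanges the roles of the two alkyl groups. Compound 2 adds 1,2 to 3-ethoxycyclohex-2-en-1-one to give 1-(but-3-en-1-yl)-3-ethoxycyclohex-2-en-1-ol F1. Dilute HCl converts this to 3-(but-3-en-1-yl)cyclohex-2-en-1-one F2 (Stork–Danheiser transposition). Asymmetric conjugate addition of Me3Al (Cu(O2CC4H3S), copper thiophene-2-carboxylate, 2 mol %, chiral phosphoramidite, Et2O, −30 °C) gives the dimethylaluminium (3R)-3-(but-3-en-1-yl)-3-methylcyclohex-1-en-1-olate F3. Et3SiOTf silylates it, and the route is rejoined at 4.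

Third is step 7, where the hindered enol triflate next to the ring fusion may couple sluggishly or the acrylate may interfere. The fallback sets out from 17 and brings in C15 as carbon monoxide. Palladium-catalysed formylation (Pd(OAc)2, Ph2P(CH2)3PPh2, CO 1 atm, Et3SiH, DMF, 70 °C) gives methyl 2-[(2R,4aR,8aR)-8-formyl-4a-methyl-1,2,3,4,4a,5,6,8a-octahydronaphthalen-2-yl]prop-2-enoate F5. Luche reduction (NaBH4, CeCl3·7H2O, MeOH, −40 °C) reduces only the aldehyde and returns the route at 19.

Further compounds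
F1 | step 1 | 1-(but-3-en-1-yl)-3-ethoxycyclohex-2-en-1-ol (racemic) | C=CCCC1(O)C=C(OCC)CCC1
F2 | step 1 | 3-(but-3-en-1-yl)cyclohex-2-en-1-one | C=CCCC1=CC(=O)CCC1
F3 | step 1 | dimethylaluminium (3R)-3-(but-3-en-1-yl)-3-methylcyclohex-1-en-1-olate | C=CCC[C@@]1(C)CCCC(O[Al](C)C)=C1
F4 | step 4 | methyl (2E)-5-[(1R)-2-(iodomethyl)-1-methyl-3-oxocyclohexyl]pent-2-enoate (both C2 epimers) | COC(=O)/C=C/CC[C@@]1(C)CCCC(=O)C1CI
F5 | step 7 | methyl 2-[(2R,4aR,8aR)-8-formyl-4a-methyl-1,2,3,4,4a,5,6,8a-octahydronaphthalen-2-yl]prop-2-enoate | C=C(C(=O)OC)[C@@H]1CC[C@@]2(C)CCC=C(C=O)[C@@H]2C1
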